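The route rests on cutting the bond between C4 of the bicyclo[3.2.1]oct-3-ene-2,8-dione core and the α-carbon of the 4-hydroxystyryl side chain. The key step is an aerobic palladium-catalysed oxidative Heck coupling that joins an (E)-alkenylboronate directly to the C4–H of the fully assembled bicyclic enone, installing the dienone without any leaving group. It exploits the cyclohexenone ring (C1–C5, C8): C4 is its only β-carbon, the bridgeheads C1 and C5 cannot enolise or aromatise, and the endo C6 aryl group shields one face. The precursor is the C4-unsubstituted enone, built from (S)-4-silyloxycyclopentenone by two anti-selective aryl conjugate additions, an aldol trap and a ring-closing enolate alkenylation.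

Key step: step 8

Remark: bicyclic compounds are numbered like the target skeleton (C1 and C5 bridgeheads, C2 next to C1, C3=C4 the ring alkene, C6 and C7 the aryl-bearing carbons, C8 the bridging carbonyl). Monocyclic ketones are numbered from the carbonyl carbon (C2 side chain, C3 and C4 aryl-bearing, C5 methylene). The carbinol carbon made in step 4 is carried as both epimers, because step 6 converts it into the C2 carbonyl.

Step 1
Reactants: 1 5-bromobenzene-1,3-diol
Product: 2 1-bromo-3,5-bis[(triisopropylsilyl)oxy]benzene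
Conditions: i-Pr3SiCl (2.4 equiv), imidazole, DMF, rt
Reagents that add atoms: triisopropylsilyl chloride, CC(C)[Si](Cl)(C(C)C)C(C)C
Why: Standard silylation of both phenols gives bulky triisopropylsilyl ethers that should survive the Grignard, amide-base and oxidation steps and fall to fluoride at the end.

Step 2
Reactants: 2 1-bromo-3,5-bis[(triisopropylsilyl)oxy]benzene; 3 (S)-4-[(tert-butyldimethylsilyl)oxy]cyclopent-2-en-1-one
Product: 6 (S)-4-{3,5-bis[(triisopropylsilyl)oxy]phenyl}cyclopent-2-en-1-one, via Grignard reagent 4 (not isolated), via silyloxy ketone 5 (not isolated)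
Conditions: 2, Mg, THF, 40 °C; then 3, CuBr·SMe2 (10 mol%), THF, −78 → −40 °C; aq NH4Cl; then DBU, CH2Cl2, 0 °C, short contact
Reagents that add atoms: none
Why: Copper-catalysed conjugate addition of the aryl Grignard reagent should occur anti to the C4 silyloxy group and base then expels silanolate by E1cB elimination, so the single stereocentre of the 4-arylcyclopentenone comes from the commercial (S)-enone.

Step 3
Reactants: 7 ethyl (Z)-3-iodoprop-2-enoate
Product: 8 (Z)-3-iodoprop-2-enal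
Conditions: i-Bu2AlH (1.05 equiv), CH2Cl2, −78 °C; aq potassium sodium tartrate; used at once as a cold solution
Reagents that add atoms: none
Why: Partial reduction of the ester with i-Bu2AlH at −78 °C should stop at the aldehyde because the tetrahedral aluminium hemiacetal is stable at that temperature, and the (Z)-alkene is kept if the aldehyde stays cold.

Step 4
Reactants: 6 (S)-4-{3,5-bis[(triisopropylsilyl)oxy]phenyl}cyclopent-2-en-1-one; 9 (4-bromophenoxy)triisopropylsilane; 8 (Z)-3-iodoprop-2-enal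
Product: 13 (2R,3R,4S)-4-{3,5-bis[(triisopropylsilyl)oxy]phenyl}-2-{(Z)-3-iodo-1-[(triethylsilyl)oxy]prop-2-en-1-yl}-3-{4-[(triisopropylsilyl)oxy]phenyl}cyclopentan-1-one (carbinol epimers), via Grignard reagent 10 (not isolated), via magnesium enolate 11 (not isolated), via magnesium aldolate 12 (not isolated)
Conditions: 9, Mg, THF; then 6, CuBr·SMe2 (10 mol%), THF, −78 → −40 °C; 8 (1.5 equiv), −78 °C; Et3SiCl, imidazole, −78 → 0 °C
Reagents that add atoms: triethylsilyl chloride, CC[Si](Cl)(CC)CC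
Why: Copper-catalysed conjugate addition should occur anti to the C4 aryl group and the magnesium enolate then adds to the aldehyde anti to the new C3 aryl group (three-component conjugate addition–aldol coupling), giving the 2,3-trans-3,4-trans ketone, while the carbinol centre is left uncontrolled and in situ silylation blocks retro-aldol cleavage.

Step 5
Reactants: 13 (2R,3R,4S)-4-{3,5-bis[(triisopropylsilyl)oxy]phenyl}-2-{(Z)-3-iodo-1-[(triethylsilyl)oxy]prop-2-en-1-yl}-3-{4-[(triisopropylsilyl)oxy]phenyl}cyclopentan-1-one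
Product: 15 (1R,5R,6R,7R)-6-{3,5-bis[(triisopropylsilyl)oxy]phenyl}-2-hydroxy-7-{4-[(triisopropylsilyl)oxy]phenyl}bicyclo[3.2.1]oct-3-en-8-one (C2 epimers), via triethylsilyl ether 14 (not isolated)
Conditions: KN(SiMe3)2 (1.1 equiv), THF, −78 °C; Pd(PPh3)4 (10 mol%), −78 °C → rt; then 1 M HCl, THF, 0 °C
Reagents that add atoms: none
Why: Kinetic deprotonation at the unsubstituted C5 methylene followed by zerovalent-palladium-catalysed intramolecular enolate alkenylation with the (Z)-alkenyl iodide should close the six-membered ring, the new bridgehead centre being fixed by the tether because the bond can only form on the ring face that carries the C2 side chain (syn to the C4 aryl group, which thereby becomes endo), and dilute acid then cleaves only the alkyl triethylsilyl ether.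

Step 6
Reactants: 15 (1R,5R,6R,7R)-6-{3,5-bis[(triisopropylsilyl)oxy]phenyl}-2-hydroxy-7-{4-[(triisopropylsilyl)oxy]phenyl}bicyclo[3.2.1]oct-3-en-8-one
Product: 16 (1R,5R,6R,7R)-6-{3,5-bis[(triisopropylsilyl)oxy]phenyl}-7-{4-[(triisopropylsilyl)oxy]phenyl}bicyclo[3.2.1]oct-3-ene-2,8-dione
Conditions: Dess–Martin periodinane, CH2Cl2, 0 °C → rt
Reagents that add atoms: none
Why: Dess–Martin oxidation of the allylic alcohol should take both C2 epimers to the single enone under neutral conditions that spare the non-enolisable 1,3-diketone from retro-Claisen cleavage.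

Step 7
Reactants: 17 tert-butyl(4-ethynylphenoxy)dimethylsilane
Product: 18 (E)-tert-butyldimethyl{4-[2-(4,4,5,5-tetramethyl-1,3,2-dioxaborolan-2-yl)ethenyl]phenoxy}silane
Conditions: pinacolborane, Cp2Zr(H)Cl (10 mol%), Et3N (10 mol%), neat, 60 °C
Reagents that add atoms: pinacolborane, CC1(C)OBOC1(C)C
Why: Zirconium-catalysed syn hydroboration of the terminal alkyne places boron on the terminal carbon and should give only the (E)-alkenylboronate.

Step 8
Reactants: 16 (1R,5R,6R,7R)-6-{3,5-bis[(triisopropylsilyl)oxy]phenyl}-7-{4-[(triisopropylsilyl)oxy]phenyl}bicyclo[3.2.1]oct-3-ene-2,8-dione; 18 (E)-tert-butyldimethyl{4-[2-(4,4,5,5-tetramethyl-1,3,2-dioxaborolan-2-yl)ethenyl]phenoxy}silane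
Product: 19 (1R,5S,6R,7R)-6-{3,5-bis[(triisopropylsilyl)oxy]phenyl}-4-[(E)-2-{4-[(tert-butyldimethylsilyl)oxy]phenyl}ethenyl]-7-{4-[(triisopropylsilyl)oxy]phenyl}bicyclo[3.2.1]oct-3-ene-2,8-dione
Conditions: 18 (2 equiv), Pd(OAc)2 (10 mol%), 2,9-dimethyl-1,10-phenanthroline (12 mol%), O2 (1 atm), DMF, 50 °C
Reagents that add atoms: none
Why: Transmetalation of 18 to divalent palladium gives an (E)-alkenylpalladium species that adds syn across the C3=C4 bond of 16, the alkenyl group going to the electrophilic β-carbon C4 on the face syn to the C8 bridge because the other face is covered by the endo C6 aryl group. The C3-bound palladium enolate then changes face through its oxygen-bound form, syn β-hydride elimination of the C4–H restores the enone and O2 reoxidises the palladium hydride; the closest known reactions are oxidative (boron) Heck couplings of cyclohexenones with arylboronic acids and of alkenylboronates with acrylates. No ring is closed and no stereocentre is created, and the four existing centres are untouched because neither bridgehead can enolise. The step needs regioselectivity for C4, retention of the (E)-alkene and chemoselectivity over the C8 ketone: C4 is the only β-carbon of the only enone, the alkene geometry is carried over from the boronate, and ketones do not insert into alkenylpalladium bonds. If the palladium enolate is protonated instead, the saturated 4-alkenyl ketone can only be dehydrogenated across C3–C4 under the same aerobic conditions, so both channels should converge on 19, and over-oxidation to a phenol is excluded by the bridge.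

Step 9
Reactants: 19 (1R,5S,6R,7R)-6-{3,5-bis[(triisopropylsilyl)oxy]phenyl}-4-[(E)-2-{4-[(tert-butyldimethylsilyl)oxy]phenyl}ethenyl]-7-{4-[(triisopropylsilyl)oxy]phenyl}bicyclo[3.2.1]oct-3-ene-2,8-dione
Product: 20 (1R,5S,6R,7R)-6-(3,5-dihydroxyphenyl)-7-(4-hydroxyphenyl)-4-[(E)-2-(4-hydroxyphenyl)ethenyl]bicyclo[3.2.1]oct-3-ene-2,8-dione
Conditions: HF·pyridine, pyridine, THF, 0 °C → rt
Reagents that add atoms: none
Why: Buffered HF·pyridine should cleave all four aryl silyl ethers without forming free phenoxide or hydroxide, which could open the 1,3-diketone by retro-Claisen or retro-Michael pathways, and no stereocentre is affected.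

Compound list
1 | 5-bromobenzene-1,3-diol | Oc1cc(O)cc(Br)c1 | starting material
2 | 1-bromo-3,5-bis[(triisopropylsilyl)oxy]benzene | Brc1cc(O[Si](C(C)C)(C(C)C)C(C)C)cc(O[Si](C(C)C)(C(C)C)C(C)C)c1 | intermediate
3 | (S)-4-[(tert-butyldimethylsilyl)oxy]cyclopent-2-en-1-one | O=C1C=C[C@@H](O[Si](C)(C)C(C)(C)C)C1 | starting material
4 | {3,5-bis[(triisopropylsilyl)oxy]phenyl}magnesium bromide | Br[Mg]c1cc(O[Si](C(C)C)(C(C)C)C(C)C)cc(O[Si](C(C)C)(C(C)C)C(C)C)c1 | intermediate
5 | (3R,4S)-3-{3,5-bis[(triisopropylsilyl)oxy]phenyl}-4-[(tert-butyldimethylsilyl)oxy]cyclopentan-1-one (3,4-trans) | O=C1C[C@H](c2cc(O[Si](C(C)C)(C(C)C)C(C)C)cc(O[Si](C(C)C)(C(C)C)C(C)C)c2)[C@@H](O[Si](C)(C)C(C)(C)C)C1 | intermediate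
6 | (S)-4-{3,5-bis[(triisopropylsilyl)oxy]phenyl}cyclopent-2-en-1-one | O=C1C[C@H](c2cc(O[Si](C(C)C)(C(C)C)C(C)C)cc(O[Si](C(C)C)(C(C)C)C(C)C)c2)C=C1 | intermediate
7 | ethyl (Z)-3-iodoprop-2-enoate | CCOC(=O)/C=C\I | starting material
8 | (Z)-3-iodoprop-2-enal | O=C/C=C\I | intermediate
9 | (4-bromophenoxy)triisopropylsilane | Brc1ccc(O[Si](C(C)C)(C(C)C)C(C)C)cc1 | starting material
10 | {4-[(triisopropylsilyl)oxy]phenyl}magnesium bromide | Br[Mg]c1ccc(O[Si](C(C)C)(C(C)C)C(C)C)cc1 | intermediate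
11 | bromomagnesium (3R,4S)-4-{3,5-bis[(triisopropylsilyl)oxy]phenyl}-3-{4-[(triisopropylsilyl)oxy]phenyl}cyclopent-1-en-1-olate (3,4-trans) | Br[Mg]OC1=C[C@H](c2ccc(O[Si](C(C)C)(C(C)C)C(C)C)cc2)[C@@H](c2cc(O[Si](C(C)C)(C(C)C)C(C)C)cc(O[Si](C(C)C)(C(C)C)C(C)C)c2)C1 | intermediate
12 | bromomagnesium alkoxide of (2R,3R,4S)-4-{3,5-bis[(triisopropylsilyl)oxy]phenyl}-2-[(Z)-1-hydroxy-3-iodoprop-2-en-1-yl]-3-{4-[(triisopropylsilyl)oxy]phenyl}cyclopentan-1-one (O–MgBr on the side-chain oxygen, carbinol epimers) | O=C1C[C@H](c2cc(O[Si](C(C)C)(C(C)C)C(C)C)cc(O[Si](C(C)C)(C(C)C)C(C)C)c2)[C@@H](c2ccc(O[Si](C(C)C)(C(C)C)C(C)C)cc2)[C@@H]1C(O[Mg]Br)/C=C\I | intermediate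
13 | (2R,3R,4S)-4-{3,5-bis[(triisopropylsilyl)oxy]phenyl}-2-{(Z)-3-iodo-1-[(triethylsilyl)oxy]prop-2-en-1-yl}-3-{4-[(triisopropylsilyl)oxy]phenyl}cyclopentan-1-one (2,3-trans, 3,4-trans, carbinol epimers) | O=C1C[C@H](c2cc(O[Si](C(C)C)(C(C)C)C(C)C)cc(O[Si](C(C)C)(C(C)C)C(C)C)c2)[C@@H](c2ccc(O[Si](C(C)C)(C(C)C)C(C)C)cc2)[C@@H]1C(O[Si](CC)(CC)CC)/C=C\I | intermediate
14 | (1R,5R,6R,7R)-6-{3,5-bis[(triisopropylsilyl)oxy]phenyl}-2-[(triethylsilyl)oxy]-7-{4-[(triisopropylsilyl)oxy]phenyl}bicyclo[3.2.1]oct-3-en-8-one (C2 epimers, 6-aryl endo, 7-aryl exo) | CC[Si](CC)(CC)OC1C=C[C@H]2C(=O)[C@@H]1[C@H](c1ccc(O[Si](C(C)C)(C(C)C)C(C)C)cc1)[C@H]2c1cc(O[Si](C(C)C)(C(C)C)C(C)C)cc(O[Si](C(C)C)(C(C)C)C(C)C)c1 | intermediate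
15 | (1R,5R,6R,7R)-6-{3,5-bis[(triisopropylsilyl)oxy]phenyl}-2-hydroxy-7-{4-[(triisopropylsilyl)oxy]phenyl}bicyclo[3.2.1]oct-3-en-8-one (C2 epimers) | OC1C=C[C@H]2C(=O)[C@@H]1[C@H](c1ccc(O[Si](C(C)C)(C(C)C)C(C)C)cc1)[C@H]2c1cc(O[Si](C(C)C)(C(C)C)C(C)C)cc(O[Si](C(C)C)(C(C)C)C(C)C)c1 | intermediate
16 | (1R,5R,6R,7R)-6-{3,5-bis[(triisopropylsilyl)oxy]phenyl}-7-{4-[(triisopropylsilyl)oxy]phenyl}bicyclo[3.2.1]oct-3-ene-2,8-dione | O=C1C=C[C@H]2C(=O)[C@@H]1[C@H](c1ccc(O[Si](C(C)C)(C(C)C)C(C)C)cc1)[C@H]2c1cc(O[Si](C(C)C)(C(C)C)C(C)C)cc(O[Si](C(C)C)(C(C)C)C(C)C)c1 | intermediate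
17 | tert-butyl(4-ethynylphenoxy)dimethylsilane | C#Cc1ccc(O[Si](C)(C)C(C)(C)C)cc1 | starting material
18 | (E)-tert-butyldimethyl{4-[2-(4,4,5,5-tetramethyl-1,3,2-dioxaborolan-2-yl)ethenyl]phenoxy}silane | CC1(C)OB(/C=C/c2ccc(O[Si](C)(C)C(C)(C)C)cc2)OC1(C)C | intermediate
19 | (1R,5S,6R,7R)-6-{3,5-bis[(triisopropylsilyl)oxy]phenyl}-4-[(E)-2-{4-[(tert-butyldimethylsilyl)oxy]phenyl}ethenyl]-7-{4-[(triisopropylsilyl)oxy]phenyl}bicyclo[3.2.1]oct-3-ene-2,8-dione | O=C1C=C(/C=C/c2ccc(O[Si](C)(C)C(C)(C)C)cc2)[C@H]2C(=O)[C@@H]1[C@H](c1ccc(O[Si](C(C)C)(C(C)C)C(C)C)cc1)[C@H]2c1cc(O[Si](C(C)C)(C(C)C)C(C)C)cc(O[Si](C(C)C)(C(C)C)C(C)C)c1 | intermediate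
20 | (1R,5S,6R,7R)-6-(3,5-dihydroxyphenyl)-7-(4-hydroxyphenyl)-4-[(E)-2-(4-hydroxyphenyl)ethenyl]bicyclo[3.2.1]oct-3-ene-2,8-dione | O=C1C=C(/C=C/c2ccc(O)cc2)[C@H]2C(=O)[C@@H]1[C@H](c1ccc(O)cc1)[C@H]2c1cc(O)cc(O)c1 | target

Total step count: 9 steps.
Longest linear sequence: 7 steps (steps 1, 2, 4, 5, 6, 8 and 9, from 5-bromobenzene-1,3-diol); steps 3 and 7 are side branches.

Steps most likely to fail

Step 8. The palladium enolate formed after insertion may be protonated faster than it undergoes β-hydride elimination, or the alkenylboronate may be used up by homocoupling and protodeboronation before it transmetalates, so that the coupling stalls. The fallback sets out from 16 and alkyne 17. Hydrozirconation of 17 (Cp2Zr(H)Cl, THF) and copper-catalysed (CuBr·SMe2) conjugate addition of the resulting (E)-alkenylzirconocene to 16 should give the saturated 4-alkenyl diketone F1, the alkenyl group being delivered to the face syn to the C8 bridge. Soft enolisation (Me3SiOTf, Et3N, CH2Cl2), possible only towards C3, should give the trimethylsilyl enol ether F2, and Saegusa–Ito oxidation (Pd(OAc)2, MeCN) should bring the route back to 19.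

Step 5. Deprotonation may occur at C2 of the cyclopentanone and expel the β-silyloxy group, or base may eliminate HI from the alkenyl iodide, before the hindered ring closure on the face syn to the C4 aryl group takes place. The fallback sets out from 13. Kinetic enol silylation (LiN(i-Pr)2, Me3SiCl, THF, −78 °C) should give the regiodefined trimethylsilyl enol ether F3. Its base-free intramolecular coupling with the alkenyl iodide under fluoride activation (Pd2(dba)3, P(t-Bu)3, CsF, toluene) should give 14 and, after the same acid treatment, rejoin the route at 15.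

Step 4. The magnesium enolate or residual arylcopper species may attack the β-iodoenal by addition–elimination or by coupling at the C–I bond, and the aldolate may revert before it is silylated. The fallback sets out from 6 and 9. The same copper-catalysed conjugate addition run in the presence of Me3SiCl should give the trimethylsilyl enol ether F4. A Mukaiyama aldol addition to 8 (BF3·OEt2, CH2Cl2, −78 °C), again anti to the C3 aryl group, should give the β-hydroxy ketone F5, and silylation (Et3SiOTf, 2,6-lutidine, CH2Cl2) should bring the route back to 13.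

Further compounds
F1 | step 8 | (1R,4S,5R,6R,7R)-6-{3,5-bis[(triisopropylsilyl)oxy]phenyl}-4-[(E)-2-{4-[(tert-butyldimethylsilyl)oxy]phenyl}ethenyl]-7-{4-[(triisopropylsilyl)oxy]phenyl}bicyclo[3.2.1]octane-2,8-dione | O=C1C[C@@H](/C=C/c2ccc(O[Si](C)(C)C(C)(C)C)cc2)[C@H]2C(=O)[C@@H]1[C@H](c1ccc(O[Si](C(C)C)(C(C)C)C(C)C)cc1)[C@H]2c1cc(O[Si](C(C)C)(C(C)C)C(C)C)cc(O[Si](C(C)C)(C(C)C)C(C)C)c1
F2 | step 8 | (1R,4R,5R,6R,7R)-6-{3,5-bis[(triisopropylsilyl)oxy]phenyl}-4-[(E)-2-{4-[(tert-butyldimethylsilyl)oxy]phenyl}ethenyl]-7-{4-[(triisopropylsilyl)oxy]phenyl}-2-[(trimethylsilyl)oxy]bicyclo[3.2.1]oct-2-en-8-one | C[Si](C)(C)OC1=C[C@@H](/C=C/c2ccc(O[Si](C)(C)C(C)(C)C)cc2)[C@H]2C(=O)[C@@H]1[C@H](c1ccc(O[Si](C(C)C)(C(C)C)C(C)C)cc1)[C@H]2c1cc(O[Si](C(C)C)(C(C)C)C(C)C)cc(O[Si](C(C)C)(C(C)C)C(C)C)c1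
F3 | step 5 | {[(3R,4R,5R)-3-{3,5-bis[(triisopropylsilyl)oxy]phenyl}-5-{(Z)-3-iodo-1-[(triethylsilyl)oxy]prop-2-en-1-yl}-4-{4-[(triisopropylsilyl)oxy]phenyl}cyclopent-1-en-1-yl]oxy}trimethylsilane (carbinol epimers) | C[Si](C)(C)OC1=C[C@H](c2cc(O[Si](C(C)C)(C(C)C)C(C)C)cc(O[Si](C(C)C)(C(C)C)C(C)C)c2)[C@@H](c2ccc(O[Si](C(C)C)(C(C)C)C(C)C)cc2)[C@@H]1C(O[Si](CC)(CC)CC)/C=C\I
F4 | step 4 | {[(3R,4S)-4-{3,5-bis[(triisopropylsilyl)oxy]phenyl}-3-{4-[(triisopropylsilyl)oxy]phenyl}cyclopent-1-en-1-yl]oxy}trimethylsilane | C[Si](C)(C)OC1=C[C@H](c2ccc(O[Si](C(C)C)(C(C)C)C(C)C)cc2)[C@@H](c2cc(O[Si](C(C)C)(C(C)C)C(C)C)cc(O[Si](C(C)C)(C(C)C)C(C)C)c2)C1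
F5 | step 4 | (2R,3R,4S)-4-{3,5-bis[(triisopropylsilyl)oxy]phenyl}-2-[(Z)-1-hydroxy-3-iodoprop-2-en-1-yl]-3-{4-[(triisopropylsilyl)oxy]phenyl}cyclopentan-1-one (carbinol epimers) | O=C1C[C@H](c2cc(O[Si](C(C)C)(C(C)C)C(C)C)cc(O[Si](C(C)C)(C(C)C)C(C)C)c2)[C@@H](c2ccc(O[Si](C(C)C)(C(C)C)C(C)C)cc2)[C@@H]1C(O)/C=C\I
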